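## Retrosynthetic overview

1. The strategy rests on ring A of the benzofuran: O1, the C4 hydroxyl and the C6 hydroxyl are mutually meta, and C7 carries the quaternary 1,1-dimethylallyl carbon between O1 and the C6 oxygen. Ring A is cut across C7–C7a, C6–C7, C4–C5 and C3a–C4 into a 2-furyl α-diazo ketone that already holds the quaternary chain and (triisopropylsiloxy)acetylene.
2. The diazo ketone comes from a 2-arylfuran by furan C5 lithiation, Weinreb acylation and deacylative diazo transfer; the aryl–furan bond is a Suzuki coupling of a chroman C5 triflate.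
3. The chroman is built first from phloroglucinol through its C4 ketone. The hydrogen bond of that ketone to the C5 hydroxyl tells the two phenols apart (C7 silyl ether, C5 triflate), which avoids the C2/C4 ambiguity of prenylating a 5-substituted resorcinol; the ketone is then reduced away.
4. Ring order: pyran ring of the chroman (step 1), furan ring brought in intact (step 6), benzene ring A last (step 11); one fluoride step then frees the three phenols.

Key step: step 11

Assumption: (triisopropylsiloxy)acetylene is not treated as a catalogue chemical and is prepared in step 10.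

## Route

Step 1
Reactants: 1 phloroglucinol; 2 3-methylbut-2-enoic acid
Product: 4 5,7-dihydroxy-2,2-dimethylchroman-4-one, via aryl enone 3 (not isolated)
Conditions: P2O5, MeSO3H, 70 °C
Reagents that add atoms: none
Why: Friedel–Crafts acylation of the threefold-symmetric triol by the unsaturated acid gives enone 3, and intramolecular oxa-Michael addition of an ortho hydroxyl closes the pyranone, so no regiochemical question arises.

Step 2
Reactants: 4 5,7-dihydroxy-2,2-dimethylchroman-4-one
Product: 5 5-hydroxy-2,2-dimethyl-7-(triisopropylsilyloxy)chroman-4-one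
Conditions: TIPSCl (1.05 equiv), imidazole, DMF, 0 °C → rt
Reagents that add atoms: triisopropylsilyl chloride, CC(C)[Si](Cl)(C(C)C)C(C)C
Why: The C5 hydroxyl is held in a hydrogen bond to the C4 carbonyl, so the bulky silyl chloride should silylate only the free C7 hydroxyl (selective phenol silylation).

Step 3
Reactants: 5 5-hydroxy-2,2-dimethyl-7-(triisopropylsilyloxy)chroman-4-one
Product: 6 2,2-dimethyl-4-oxo-7-(triisopropylsilyloxy)chroman-5-yl trifluoromethanesulfonate
Conditions: Tf2O, pyridine, CH2Cl2, 0 °C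
Reagents that add atoms: trifluoromethanesulfonic anhydride, O=S(=O)(OS(=O)(=O)C(F)(F)F)C(F)(F)F
Why: Triflic anhydride with pyridine sulfonylates the remaining chelated phenol (aryl triflate formation), while the aryl silyl ether and the ketone are inert.

Step 4
Reactants: 6 2,2-dimethyl-4-oxo-7-(triisopropylsilyloxy)chroman-5-yl trifluoromethanesulfonate
Product: 7 4-hydroxy-2,2-dimethyl-7-(triisopropylsilyloxy)chroman-5-yl trifluoromethanesulfonate (racemic)
Conditions: NaBH4, THF–MeOH, 0 °C
Reagents that add atoms: none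
Why: Borohydride 1,2-reduction of the aryl ketone leaves the triflate and the silyl ether untouched at 0 °C; the new C4 stereocentre is racemic and is removed in step 5.

Step 5
Reactants: 7 4-hydroxy-2,2-dimethyl-7-(triisopropylsilyloxy)chroman-5-yl trifluoromethanesulfonate
Product: 9 2,2-dimethyl-7-(triisopropylsilyloxy)chroman-5-yl trifluoromethanesulfonate, via benzylic cation 8 (not isolated)
Conditions: Et3SiH, CF3CO2H, CH2Cl2, 0 °C
Reagents that add atoms: none
Why: Ionic hydrogenation: the acid ionises the benzylic alcohol to cation 8, stabilised by the para silyloxy group and the ortho ring oxygen, and the silane delivers hydride; any chromene formed by proton loss is re-protonated to the same cation.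

Step 6
Reactants: 9 2,2-dimethyl-7-(triisopropylsilyloxy)chroman-5-yl trifluoromethanesulfonate; 10 furan-2-boronic acid
Product: 11 2-[2,2-dimethyl-7-(triisopropylsilyloxy)chroman-5-yl]furan
Conditions: Pd(OAc)2 (cat.), SPhos (cat.), K3PO4, THF–H2O, 40 °C; 10 in excess (1.5 equiv)
Reagents that add atoms: none
Why: Suzuki–Miyaura coupling; the electron-rich biaryl phosphine makes oxidative addition into the ortho-substituted aryl triflate and transmetalation fast at 40 °C, so coupling should outrun protodeboronation of the 2-furylboronic acid.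

Step 7
Reactants: 12 3,3-dimethylpent-4-enoic acid
Product: 14 N-methoxy-N,3,3-trimethylpent-4-enamide, via acyl imidazolide 13 (not isolated)
Conditions: CDI, CH2Cl2, rt; then MeNH(OMe)·HCl, rt
Reagents that add atoms: N,O-dimethylhydroxylamine hydrochloride, CNOC.Cl
Why: Activation of the acid as imidazolide 13 and aminolysis gives the Weinreb amide; the acid has no other reactive group.

Step 8
Reactants: 11 2-[2,2-dimethyl-7-(triisopropylsilyloxy)chroman-5-yl]furan; 14 N-methoxy-N,3,3-trimethylpent-4-enamide
Product: 17 1-{5-[2,2-dimethyl-7-(triisopropylsilyloxy)chroman-5-yl]furan-2-yl}-3,3-dimethylpent-4-en-1-one, via furyllithium 15 (not isolated), via tetrahedral adduct 16 (not isolated)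
Conditions: n-BuLi, THF, −78 → 0 °C; then 14, −78 → 0 °C; H2O
Reagents that add atoms: none
Why: The only free furan α-position (C5) is the most acidic C–H and is lithiated, and the Weinreb amide acylates 15 through chelated adduct 16, which blocks over-addition until work-up.

Step 9
Reactants: 17 1-{5-[2,2-dimethyl-7-(triisopropylsilyloxy)chroman-5-yl]furan-2-yl}-3,3-dimethylpent-4-en-1-one
Product: 20 2-diazo-1-{5-[2,2-dimethyl-7-(triisopropylsilyloxy)chroman-5-yl]furan-2-yl}-3,3-dimethylpent-4-en-1-one, via lithium enolate 18 (not isolated), via trifluoroacetyl ketone 19 (not isolated)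
Conditions: LiN(SiMe3)2, THF, −78 °C; CF3CO2CH2CF3; dilute HCl work-up; then MsN3, Et3N, H2O (1 equiv), MeCN, rt
Reagents that add atoms: methanesulfonyl azide, CS(=O)(=O)N=[N+]=[N-]
Why: Detrifluoroacetylative diazo transfer: enolate 18 is C-acylated by the trifluoroacetate, and the activated 1,3-dicarbonyl 19 takes N2 from the small, linear sulfonyl azide with loss of the trifluoroacetyl group as its N-sulfonyl amide, under conditions mild enough for the aryl silyl ether.

Step 10
Reactants: 21 ethyl formate
Product: 24 (triisopropylsiloxy)acetylene, via dibromo enolate 22 (not isolated), via lithium ethynolate 23 (not isolated)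
Conditions: CH2Br2, LiN(i-Pr)2, THF, −78 °C; 21; LiN(SiMe3)2, −78 → −20 °C; n-BuLi, −78 °C → rt; TIPSCl, −78 °C → rt
Reagents that add atoms: dibromomethane, BrCBr; triisopropylsilyl chloride, CC(C)[Si](Cl)(C(C)C)C(C)C
Why: Kowalski ester homologation stopped at the ynolate: dibromomethyllithium adds to the formate, collapse and enolisation give 22, bromine–lithium exchange and 1,2-shift in the carbenoid give ynolate 23, and the bulky silyl chloride traps it on oxygen.

Step 11
Reactants: 20 2-diazo-1-{5-[2,2-dimethyl-7-(triisopropylsilyloxy)chroman-5-yl]furan-2-yl}-3,3-dimethylpent-4-en-1-one; 24 (triisopropylsiloxy)acetylene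
Product: 29 2-[2,2-dimethyl-7-(triisopropylsilyloxy)chroman-5-yl]-7-(2-methylbut-3-en-2-yl)-6-(triisopropylsilyloxy)benzofuran-4-ol, via furylketene 25 (not isolated), via siloxycyclobutenone 26 (not isolated), via dienylketene 27 (not isolated), via cyclohexadienone 28 (not isolated)
Conditions: 24 (3 equiv), hν (medium-pressure Hg lamp, Pyrex), ClCH2CH2Cl, rt; then 80 °C
Reagents that add atoms: none
Why: Proposed new method: irradiation should expel N2 from 20 with 1,2-shift of the 2-furyl group to the diazo carbon (photochemical Wolff rearrangement), giving ketene 25 whose α-carbon (future C7) already bears the quaternary chain and is now bonded to furan C2 (future C7a); the closest known reaction type is the photochemical diazo ketone–siloxyalkyne benzannulation of heteroaryl diazomethyl ketones (second-generation Danheiser benzannulation), which has not been run with a tert-alkyl group on the diazo carbon. The electron-rich alkyne 24 then adds [2+2] to the ketene C=C, its nucleophilic CH terminus bonding to the ketene carbonyl carbon (C4–C5) and its oxygenated carbon to the α-carbon (C6–C7), to give the strained cyclobutenone 26. Four-electron electrocyclic opening of 26 (by light or heat) gives dienylketene 27, and ring A is closed by a thermal disrotatory six-electron electrocyclisation of 27 onto furan C3 (C3a–C4), after which cyclohexadienone 28 tautomerises to the phenol, so that the C4 hydroxyl arrives free and O6 silylated. No stereocentre remains in 29; those of 26 and 28 are transient and racemic. The step needs (a) the [2+2] regiochemistry, secured by the polarisation of the siloxyalkyne, (b) the dienylketene geometry with the furyl group cis to the ketene arm, secured because the other isomer cannot cyclise and re-closes to 26 on heating, and (c) furyl migration faster than 1,2-shift of methyl or vinyl from the quaternary carbon, for which the high migratory aptitude of the heteroaryl group and direct excitation (N2 loss concerted with migration) are relied on. Strain release in 26 and aromatisation drive the cascade.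

Step 12
Reactants: 29 2-[2,2-dimethyl-7-(triisopropylsilyloxy)chroman-5-yl]-7-(2-methylbut-3-en-2-yl)-6-(triisopropylsilyloxy)benzofuran-4-ol
Product: 30 2-(7-hydroxy-2,2-dimethylchroman-5-yl)-7-(2-methylbut-3-en-2-yl)benzofuran-4,6-diol
Conditions: n-Bu4NF, AcOH, THF, 0 °C → rt
Reagents that add atoms: none
Why: Fluoride cleaves both aryl silyl ethers (Si–F bond formation), and the acetic acid buffer keeps the electron-rich triphenol and the ortho-(1,1-dimethylallyl)phenol from base- or air-induced side reactions.

## Compound list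

1 | phloroglucinol | Oc1cc(O)cc(O)c1 | starting material
2 | 3-methylbut-2-enoic acid | CC(C)=CC(=O)O | starting material
3 | 3-methyl-1-(2,4,6-trihydroxyphenyl)but-2-en-1-one | CC(C)=CC(=O)c1c(O)cc(O)cc1O | intermediate (not isolated)
4 | 5,7-dihydroxy-2,2-dimethylchroman-4-one | CC1(C)CC(=O)c2c(O)cc(O)cc2O1 | intermediate
5 | 5-hydroxy-2,2-dimethyl-7-(triisopropylsilyloxy)chroman-4-one | CC1(C)CC(=O)c2c(O)cc(O[Si](C(C)C)(C(C)C)C(C)C)cc2O1 | intermediate
6 | 2,2-dimethyl-4-oxo-7-(triisopropylsilyloxy)chroman-5-yl trifluoromethanesulfonate | CC1(C)CC(=O)c2c(OS(=O)(=O)C(F)(F)F)cc(O[Si](C(C)C)(C(C)C)C(C)C)cc2O1 | intermediate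
7 | 4-hydroxy-2,2-dimethyl-7-(triisopropylsilyloxy)chroman-5-yl trifluoromethanesulfonate (racemic) | CC1(C)CC(O)c2c(OS(=O)(=O)C(F)(F)F)cc(O[Si](C(C)C)(C(C)C)C(C)C)cc2O1 | intermediate
8 | 2,2-dimethyl-5-(trifluoromethylsulfonyloxy)-7-(triisopropylsilyloxy)chroman-4-yl cation | CC1(C)C[CH+]c2c(OS(=O)(=O)C(F)(F)F)cc(O[Si](C(C)C)(C(C)C)C(C)C)cc2O1 | intermediate (not isolated)
9 | 2,2-dimethyl-7-(triisopropylsilyloxy)chroman-5-yl trifluoromethanesulfonate | CC1(C)CCc2c(OS(=O)(=O)C(F)(F)F)cc(O[Si](C(C)C)(C(C)C)C(C)C)cc2O1 | intermediate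
10 | furan-2-boronic acid | OB(O)c1ccco1 | starting material
11 | 2-[2,2-dimethyl-7-(triisopropylsilyloxy)chroman-5-yl]furan | CC1(C)CCc2c(-c3ccco3)cc(O[Si](C(C)C)(C(C)C)C(C)C)cc2O1 | intermediate
12 | 3,3-dimethylpent-4-enoic acid | C=CC(C)(C)CC(=O)O | starting material
13 | 1-(imidazol-1-yl)-3,3-dimethylpent-4-en-1-one | C=CC(C)(C)CC(=O)n1ccnc1 | intermediate (not isolated)
14 | N-methoxy-N,3,3-trimethylpent-4-enamide | C=CC(C)(C)CC(=O)N(C)OC | intermediate
15 | {5-[2,2-dimethyl-7-(triisopropylsilyloxy)chroman-5-yl]furan-2-yl}lithium | [Li]c1ccc(-c2cc(O[Si](C(C)C)(C(C)C)C(C)C)cc3c2CCC(C)(C)O3)o1 | intermediate (not isolated)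
16 | lithium alkoxide of the N-methoxy-N-methyl hemiaminal of ketone 17 | C=CC(C)(C)CC(O[Li])(N(C)OC)c1ccc(-c2cc(O[Si](C(C)C)(C(C)C)C(C)C)cc3c2CCC(C)(C)O3)o1 | intermediate (not isolated)
17 | 1-{5-[2,2-dimethyl-7-(triisopropylsilyloxy)chroman-5-yl]furan-2-yl}-3,3-dimethylpent-4-en-1-one | C=CC(C)(C)CC(=O)c1ccc(-c2cc(O[Si](C(C)C)(C(C)C)C(C)C)cc3c2CCC(C)(C)O3)o1 | intermediate
18 | lithium (Z)-enolate of ketone 17 | C=CC(C)(C)/C=C(\O[Li])c1ccc(-c2cc(O[Si](C(C)C)(C(C)C)C(C)C)cc3c2CCC(C)(C)O3)o1 | intermediate (not isolated)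
19 | 1-{5-[2,2-dimethyl-7-(triisopropylsilyloxy)chroman-5-yl]furan-2-yl}-4,4,4-trifluoro-2-(2-methylbut-3-en-2-yl)butane-1,3-dione (racemic) | C=CC(C)(C)C(C(=O)C(F)(F)F)C(=O)c1ccc(-c2cc(O[Si](C(C)C)(C(C)C)C(C)C)cc3c2CCC(C)(C)O3)o1 | intermediate (not isolated)
20 | 2-diazo-1-{5-[2,2-dimethyl-7-(triisopropylsilyloxy)chroman-5-yl]furan-2-yl}-3,3-dimethylpent-4-en-1-one | C=CC(C)(C)C(=[N+]=[N-])C(=O)c1ccc(-c2cc(O[Si](C(C)C)(C(C)C)C(C)C)cc3c2CCC(C)(C)O3)o1 | intermediate
21 | ethyl formate | CCOC=O | starting material
22 | lithium 2,2-dibromoethen-1-olate | [Li]OC=C(Br)Br | intermediate (not isolated)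
23 | lithium ethynolate | [Li]OC#C | intermediate (not isolated)
24 | (triisopropylsiloxy)acetylene | C#CO[Si](C(C)C)(C(C)C)C(C)C | intermediate
25 | 2-{5-[2,2-dimethyl-7-(triisopropylsilyloxy)chroman-5-yl]furan-2-yl}-3,3-dimethylpenta-1,4-dien-1-one (ketene) | C=CC(C)(C)C(=C=O)c1ccc(-c2cc(O[Si](C(C)C)(C(C)C)C(C)C)cc3c2CCC(C)(C)O3)o1 | intermediate (not isolated)
26 | 4-{5-[2,2-dimethyl-7-(triisopropylsilyloxy)chroman-5-yl]furan-2-yl}-4-(2-methylbut-3-en-2-yl)-3-(triisopropylsilyloxy)cyclobut-2-en-1-one (racemic) | C=CC(C)(C)C1(c2ccc(-c3cc(O[Si](C(C)C)(C(C)C)C(C)C)cc4c3CCC(C)(C)O4)o2)C(=O)C=C1O[Si](C(C)C)(C(C)C)C(C)C | intermediate (not isolated)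
27 | (E)-4-{5-[2,2-dimethyl-7-(triisopropylsilyloxy)chroman-5-yl]furan-2-yl}-5,5-dimethyl-3-(triisopropylsilyloxy)hepta-1,3,6-trien-1-one | C=CC(C)(C)/C(c1ccc(-c2cc(O[Si](C(C)C)(C(C)C)C(C)C)cc3c2CCC(C)(C)O3)o1)=C(/C=C=O)O[Si](C(C)C)(C(C)C)C(C)C | intermediate (not isolated)
28 | 2-[2,2-dimethyl-7-(triisopropylsilyloxy)chroman-5-yl]-7-(2-methylbut-3-en-2-yl)-6-(triisopropylsilyloxy)-3aH-benzofuran-4-one (racemic) | O=C1C=C(O[Si](C(C)C)(C(C)C)C(C)C)C(C(C)(C)C=C)=C2OC(c3cc(O[Si](C(C)C)(C(C)C)C(C)C)cc4c3CCC(C)(C)O4)=CC12 | intermediate (not isolated)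
29 | 2-[2,2-dimethyl-7-(triisopropylsilyloxy)chroman-5-yl]-7-(2-methylbut-3-en-2-yl)-6-(triisopropylsilyloxy)benzofuran-4-ol | C=CC(C)(C)c1c(O[Si](C(C)C)(C(C)C)C(C)C)cc(O)c2cc(-c3cc(O[Si](C(C)C)(C(C)C)C(C)C)cc4c3CCC(C)(C)O4)oc12 | intermediate
30 | 2-(7-hydroxy-2,2-dimethylchroman-5-yl)-7-(2-methylbut-3-en-2-yl)benzofuran-4,6-diol | C=CC(C)(C)c1c(O)cc(O)c2cc(-c3cc(O)cc4c3CCC(C)(C)O4)oc12 | target

## Step count and risks

Total steps: 12. Longest linear sequence: 10 steps (steps 1–6, 8, 9, 11, 12); steps 7 and 10 are side branches.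

**Step 11 (key step).** The tert-alkyl group on the diazo carbon disfavours the s-Z conformer from which furyl migration is concerted with N2 loss. A free carbene may then undergo 1,2-shift of methyl or vinyl from the quaternary carbon faster than Wolff rearrangement. The dienylketene isomer with the quaternary group turned inward may also be captured by its own vinyl group instead of re-closing. The fallback makes the same ketene without any carbene, by dehydrochlorination of an acid chloride, and uses the known thermal ketene–siloxyalkyne cycloaddition and electrocyclic cascade. It sets out from 11 and comes back at ketene 25, and so at 29. Compound 11 is lithiated as in step 8 and acylated with N-methoxy-N-methylacetamide to the methyl ketone F1. Detrifluoroacetylative diazo transfer, here on an unhindered methyl ketone, gives the diazomethyl ketone F2. Silver benzoate and Et3N in THF with 3-methylbut-2-en-1-ol (Arndt–Eistert conditions) give the prenyl furylacetate F3. Ireland–Claisen rearrangement (LiN(i-Pr)2, Me3SiCl, THF, −78 °C → rt, then aqueous acid) builds the quaternary carbon and gives the acid F4. Oxalyl chloride gives the acid chloride F5. Et3N in toluene in the presence of 24 then gives 25 and cyclobutenone 26, and heating to 80–110 °C carries 26 through 27 and 28 to 29.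

**Step 9.** Carbon–nitrogen bond formation at the dicarbonyl carbon that is flanked by the quaternary centre may be so slow that retro-Claisen loss of the trifluoroacetyl group returns ketone 17. The fallback forms the C–N bond on the mono-carbonyl enolate, where only a tertiary centre is made, and converts the azide into the diazo group afterwards. It sets out from 17 and comes back at 20. The potassium enolate (KN(SiMe3)2, THF, −78 °C) is treated with 2,4,6-triisopropylbenzenesulfonyl azide and quenched with AcOH (electrophilic enolate azidation) to give the azido ketone F6. N-Succinimidyl 3-(diphenylphosphino)propanoate in wet THF converts F6 into the acyl triazene F7, and NaHCO3 fragments F7 to 20 (phosphine-mediated azide-to-diazo conversion).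

**Step 10.** The carbenoid may add a second time to the formate-derived aldehyde before enolisation, or the unhindered ynolate may be silylated on carbon, so that little siloxyalkyne is obtained. The fallback replaces the silyl ynol ether by an alkynyl ether made by the alkoxide–trichloroethylene route and removes its O-substituent with fluoride at the end. It sets out from 20 and comes back at 30. 2-(Trimethylsilyl)ethanol, KH and trichloroethylene give the dichlorovinyl ether F8. n-BuLi followed by MeOH gives 2-(trimethylsilyl)ethoxyacetylene F9. Irradiation of 20 with F9 as in step 11 gives the benzofuranol F10, which carries a 2-(trimethylsilyl)ethyl ether at O6. n-Bu4NF in DMF with warming cleaves the silyl ether and the 2-(trimethylsilyl)ethyl ether together to give 30.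

## Further compounds

F1 | step 11 | 1-{5-[2,2-dimethyl-7-(triisopropylsilyloxy)chroman-5-yl]furan-2-yl}ethanone | CC(=O)c1ccc(-c2cc(O[Si](C(C)C)(C(C)C)C(C)C)cc3c2CCC(C)(C)O3)o1
F2 | step 11 | 2-diazo-1-{5-[2,2-dimethyl-7-(triisopropylsilyloxy)chroman-5-yl]furan-2-yl}ethanone | [N-]=[N+]=CC(=O)c1ccc(-c2cc(O[Si](C(C)C)(C(C)C)C(C)C)cc3c2CCC(C)(C)O3)o1
F3 | step 11 | 3-methylbut-2-enyl 2-{5-[2,2-dimethyl-7-(triisopropylsilyloxy)chroman-5-yl]furan-2-yl}acetate | CC(C)=CCOC(=O)Cc1ccc(-c2cc(O[Si](C(C)C)(C(C)C)C(C)C)cc3c2CCC(C)(C)O3)o1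
F4 | step 11 | 2-{5-[2,2-dimethyl-7-(triisopropylsilyloxy)chroman-5-yl]furan-2-yl}-3,3-dimethylpent-4-enoic acid (racemic) | C=CC(C)(C)C(C(=O)O)c1ccc(-c2cc(O[Si](C(C)C)(C(C)C)C(C)C)cc3c2CCC(C)(C)O3)o1
F5 | step 11 | 2-{5-[2,2-dimethyl-7-(triisopropylsilyloxy)chroman-5-yl]furan-2-yl}-3,3-dimethylpent-4-enoyl chloride (racemic) | C=CC(C)(C)C(C(=O)Cl)c1ccc(-c2cc(O[Si](C(C)C)(C(C)C)C(C)C)cc3c2CCC(C)(C)O3)o1
F6 | step 9 | 2-azido-1-{5-[2,2-dimethyl-7-(triisopropylsilyloxy)chroman-5-yl]furan-2-yl}-3,3-dimethylpent-4-en-1-one (racemic) | C=CC(C)(C)C(N=[N+]=[N-])C(=O)c1ccc(-c2cc(O[Si](C(C)C)(C(C)C)C(C)C)cc3c2CCC(C)(C)O3)o1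
F7 | step 9 | acyl triazene from F6 and the 3-(diphenylphosphoryl)propanoyl group (racemic) | C=CC(C)(C)C(N=NNC(=O)CCP(=O)(c1ccccc1)c1ccccc1)C(=O)c1ccc(-c2cc(O[Si](C(C)C)(C(C)C)C(C)C)cc3c2CCC(C)(C)O3)o1
F8 | step 10 | (E)-1,2-dichlorovinyl 2-(trimethylsilyl)ethyl ether | Cl/C=C(/Cl)OCC[Si](C)(C)C
F9 | step 10 | 2-(trimethylsilyl)ethoxyacetylene | C#COCC[Si](C)(C)C
F10 | step 10 | 2-[2,2-dimethyl-7-(triisopropylsilyloxy)chroman-5-yl]-7-(2-methylbut-3-en-2-yl)-6-[2-(trimethylsilyl)ethoxy]benzofuran-4-ol | C=CC(C)(C)c1c(OCC[Si](C)(C)C)cc(O)c2cc(-c3cc(O[Si](C(C)C)(C(C)C)C(C)C)cc4c3CCC(C)(C)O4)oc12
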